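## Retrosynthetic overview

1. Target 17 comes from 16 by removal of seven MOM ethers.
2. The cyclohexene of 16 comes from keto-vinylcyclobutane 15 by an ionic ring expansion (1,3-shift of the aroyl-bearing carbon). This step forms the six-membered ring and sets C1 and C6.
3. Cyclobutane 15 comes from an enantioselective crossed [2+2] photocycloaddition of 2'-hydroxychalcone 8 with the isopropenyl end of diene chalcone 14. This step sets C5.
4. 8 comes from aldehyde 4 and ketone 7. 14 comes from aldehyde 4 and diene ketone 13, itself from iodide 10 and enyne 11. All arenes come from resorcinol 1 and acetic acid 5.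
5. Ring order: aromatic rings (from resorcinol), then the cyclobutane, then the cyclohexene.

The enantiomer of t-Bu-PyBox/Sc(OTf)3 that gives the (S)-configured aryl-bearing ring carbon is used in step 10.

Numbering used: in the cyclohexene, C1 carries the chalcone aryl group, C2=C3(Me), C4 is CH2, C5 carries the 2,4-dioxygenated phenyl and C6 the aroyl group. The target is (1S,5S,6R), with C1-aryl cis to C6-aroyl and C6-aroyl trans to C5-aryl. In the cyclobutane, C1 carries the aroyl group, C2 is quaternary, C3 is CH2 and C4 carries the aryl group.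

## Route

Step 1
Reactants: 1 resorcinol
Product: 3 2,4-dihydroxybenzaldehyde, via aryl iminium chloride 2 (not isolated)
Conditions: POCl3, DMF, MeCN, −15 → 25 °C; then H2O, 50 °C
Reagents that add atoms: N,N-dimethylformamide, CN(C)C=O; water, O; phosphoryl chloride, O=P(Cl)(Cl)Cl (supplies only the chloride counter-ion of 2)
Why: Vilsmeier–Haack formylation attacks the carbon para to one hydroxyl and ortho to the other, and the iminium salt is hydrolysed to the aldehyde on warming in water.

Step 2
Reactants: 3 2,4-dihydroxybenzaldehyde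
Product: 4 2,4-bis(methoxymethoxy)benzaldehyde
Conditions: NaH (2.3 equiv), MOMCl (2.3 equiv), DMF, 0 °C → rt
Reagents that add atoms: chloromethyl methyl ether, COCCl
Why: Williamson-type O-alkylation of both sodium phenoxides, with NaH strong enough to alkylate the chelated 2-OH as well.

Step 3
Reactants: 1 resorcinol; 5 acetic acid
Product: 6 1-(2,4-dihydroxyphenyl)ethanone
Conditions: ZnCl2, AcOH, 140 °C
Reagents that add atoms: none
Why: Nencki (Friedel–Crafts) C-acylation of resorcinol at the position ortho/para to the two hydroxyls.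

Step 4
Reactants: 6 1-(2,4-dihydroxyphenyl)ethanone
Product: 7 1-[2-hydroxy-4-(methoxymethoxy)phenyl]ethanone
Conditions: MOMCl (1.05 equiv), K2CO3, acetone, 0 °C → rt
Reagents that add atoms: chloromethyl methyl ether, COCCl
Why: selective Williamson alkylation of the 4-OH, because the 2-OH is hydrogen-bonded to the ketone and is not alkylated with K2CO3.

Step 5
Reactants: 7 1-[2-hydroxy-4-(methoxymethoxy)phenyl]ethanone; 4 2,4-bis(methoxymethoxy)benzaldehyde
Product: 8 (E)-3-[2,4-bis(methoxymethoxy)phenyl]-1-[2-hydroxy-4-(methoxymethoxy)phenyl]prop-2-en-1-one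
Conditions: KOH, EtOH/H2O, rt
Reagents that add atoms: none
Why: Claisen–Schmidt aldol condensation, with E1cB dehydration giving the E enone and leaving the 2'-OH free for later chelation.

Step 6
Reactants: 6 1-(2,4-dihydroxyphenyl)ethanone
Product: 9 1-(2,4-dihydroxy-3-iodophenyl)ethanone
Conditions: I2 (0.4 equiv), HIO3 (0.2 equiv), EtOH/H2O, 35 °C
Reagents that add atoms: iodine, II; iodic acid, OI(=O)=O
Why: electrophilic aromatic iodination at the carbon between the two hydroxyls (doubly ortho-activated), with I2/HIO3 delivering all iodine to the arene.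

Step 7
Reactants: 9 1-(2,4-dihydroxy-3-iodophenyl)ethanone
Product: 10 1-[3-iodo-2,4-bis(methoxymethoxy)phenyl]ethanone
Conditions: NaH (2.3 equiv), MOMCl (2.3 equiv), DMF, 0 °C → rt
Reagents that add atoms: chloromethyl methyl ether, COCCl
Why: Williamson-type O-alkylation of both phenoxides, which are far more acidic than the methyl ketone, so no enolate forms.

Step 8
Reactants: 10 1-[3-iodo-2,4-bis(methoxymethoxy)phenyl]ethanone; 11 2-methylbut-1-en-3-yne
Product: 13 1-[2,4-bis(methoxymethoxy)-3-[(1E)-3-methylbuta-1,3-dien-1-yl]phenyl]ethanone, via (E)-dienyl pinacol boronate 12 (not isolated)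
Conditions: 11, HBpin, Cp2Zr(H)Cl (5 mol %), Et3N (10 mol %), sealed tube, 60 °C; then 10, Pd(OAc)2 (5 mol %), SPhos, K3PO4, dioxane/H2O, 80 °C
Reagents that add atoms: pinacolborane, CC1(C)OBOC1(C)C (adds the boron group of 12 only; nothing from it stays in 13)
Why: syn-hydroboration of the terminal alkyne gives the (E)-dienylboronate, and Suzuki–Miyaura coupling with the di-ortho-substituted aryl iodide (SPhos ligand) retains the alkene geometry.

Step 9
Reactants: 13 1-[2,4-bis(methoxymethoxy)-3-[(1E)-3-methylbuta-1,3-dien-1-yl]phenyl]ethanone; 4 2,4-bis(methoxymethoxy)benzaldehyde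
Product: 14 (E)-1-[2,4-bis(methoxymethoxy)-3-[(1E)-3-methylbuta-1,3-dien-1-yl]phenyl]-3-[2,4-bis(methoxymethoxy)phenyl]prop-2-en-1-one
Conditions: KOH, EtOH/THF, rt
Reagents that add atoms: none
Why: Claisen–Schmidt aldol condensation giving the E enone, with the diene and MOM ethers inert to hydroxide.

Step 10
Reactants: 8 (E)-3-[2,4-bis(methoxymethoxy)phenyl]-1-[2-hydroxy-4-(methoxymethoxy)phenyl]prop-2-en-1-one; 14 diene chalcone (1.5 equiv, excess recovered)
Product: 15 keto-vinylcyclobutane (1R,4S; both C2 epimers), i.e. [4-[2,4-bis(methoxymethoxy)phenyl]-2-methyl-2-[(E)-2-arylethenyl]cyclobutyl][2-hydroxy-4-(methoxymethoxy)phenyl]methanone, where aryl is the 2,6-bis(methoxymethoxy)-3-cinnamoyl ring of 14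
Conditions: Sc(OTf)3 (10 mol %), t-Bu-PyBox (15 mol %, handedness selected for the 4S product), Ru(bpy)3(PF6)2 (2.5 mol %), i-PrOAc/MeCN 3:1, blue LEDs, 0 °C
Reagents that add atoms: none
Why: crossed enone–diene [2+2] photocycloaddition under Lewis-acid-catalysed triplet sensitisation, in which only the chalcone chelated through its free 2'-OH to the chiral scandium–PyBox complex is sensitised by Ru(bpy)3(PF6)2, its β-carbon adds to the unhindered CH2 terminus of the diene and the resulting α-keto/aryl-allyl 1,4-diradical closes at the tertiary allyl terminus; the ligand shields one enone face and sets cyclobutane C4 as S, diradical relaxation places aroyl and aryl trans (C1 R), and C2 forms as both epimers, which is harmless because C2 becomes sp2 in step 11.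

Step 11
Reactants: 15 keto-vinylcyclobutane (both C2 epimers)
Product: 16 (E)-1-[3-[(1S,5S,6R)-5-[2,4-bis(methoxymethoxy)phenyl]-6-[2-hydroxy-4-(methoxymethoxy)benzoyl]-3-methylcyclohex-2-en-1-yl]-2,4-bis(methoxymethoxy)phenyl]-3-[2,4-bis(methoxymethoxy)phenyl]prop-2-en-1-one
Conditions: Sc(OTf)3 (10 mol %), 2,6-di-tert-butylpyridine (10 mol %), 4 Å MS, CH2Cl2, −40 → 0 °C
Reagents that add atoms: none
Why: Proposed new method: a Lewis-acid-catalysed ionic 1,3-shift (vinylcyclobutane-to-cyclohexene ring expansion) in which scandium chelation of the 2-hydroxyaryl ketone turns the cyclobutane C1–C2 bond into a donor–acceptor bond that heterolyses, with relief of about 26 kcal/mol of strain, to a tethered scandium enolate/1-aryl-3,3-dialkylallyl cation pair stabilised by the two ortho-alkoxy groups; return to the four-membered ring only interconverts the C2 epimers, whereas attack of the enolate carbon on the benzylic allyl terminus closes the strain-free six-membered ring irreversibly, with A(1,3) strain in the enolate placing the new C6 aroyl trans to the C5 aryl, and the retained E geometry of the cation together with the compact, least charge-separated (endo-like) ion-pair geometry in CH2Cl2 placing the C1 aryl cis to the aroyl group, so that the pre-set C5 (S) centre dictates 1S and 6R; the closest known reaction types are the Lewis-acid-catalysed donor–acceptor vinylcyclopropane-to-cyclopentene rearrangement and the ring-opening annulations of donor–acceptor cyclobutanes.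

Step 12
Reactants: 16 hepta-MOM-protected cyclohexene
Product: 17 (E)-1-[3-[(1S,5S,6R)-6-(2,4-dihydroxybenzoyl)-5-(2,4-dihydroxyphenyl)-3-methylcyclohex-2-en-1-yl]-2,4-dihydroxyphenyl]-3-(2,4-dihydroxyphenyl)prop-2-en-1-one (target)
Conditions: HCl (1.25 M in MeOH), THF, 0 °C → rt; NaHCO3 quench
Reagents that add atoms: none
Why: acid-catalysed transacetalisation of the seven aryl MOM ethers to dimethoxymethane, kept short and at or below room temperature so that the stereocentres, the chalcone and the cyclohexene are untouched.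

## Compound list

1 | resorcinol | Oc1cccc(O)c1 | starting material
2 | [(2,4-dihydroxyphenyl)methylidene]dimethyliminium chloride | C[N+](C)=Cc1ccc(O)cc1O.[Cl-] | intermediate (not isolated)
3 | 2,4-dihydroxybenzaldehyde | O=Cc1ccc(O)cc1O | intermediate
4 | 2,4-bis(methoxymethoxy)benzaldehyde | O=Cc1ccc(OCOC)cc1OCOC | intermediate
5 | acetic acid | CC(=O)O | starting material
6 | 1-(2,4-dihydroxyphenyl)ethanone | CC(=O)c1ccc(O)cc1O | intermediate
7 | 1-[2-hydroxy-4-(methoxymethoxy)phenyl]ethanone | CC(=O)c1ccc(OCOC)cc1O | intermediate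
8 | (E)-3-[2,4-bis(methoxymethoxy)phenyl]-1-[2-hydroxy-4-(methoxymethoxy)phenyl]prop-2-en-1-one | O=C(/C=C/c1ccc(OCOC)cc1OCOC)c1ccc(OCOC)cc1O | intermediate
9 | 1-(2,4-dihydroxy-3-iodophenyl)ethanone | CC(=O)c1ccc(O)c(I)c1O | intermediate
10 | 1-[3-iodo-2,4-bis(methoxymethoxy)phenyl]ethanone | CC(=O)c1ccc(OCOC)c(I)c1OCOC | intermediate
11 | 2-methylbut-1-en-3-yne | C=C(C)C#C | starting material
12 | (E)-4,4,5,5-tetramethyl-2-(3-methylbuta-1,3-dien-1-yl)-1,3,2-dioxaborolane | CC(=C)/C=C/B1OC(C)(C)C(C)(C)O1 | intermediate (not isolated)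
13 | 1-[2,4-bis(methoxymethoxy)-3-[(1E)-3-methylbuta-1,3-dien-1-yl]phenyl]ethanone | CC(=O)c1ccc(OCOC)c(/C=C/C(C)=C)c1OCOC | intermediate
14 | (E)-1-[2,4-bis(methoxymethoxy)-3-[(1E)-3-methylbuta-1,3-dien-1-yl]phenyl]-3-[2,4-bis(methoxymethoxy)phenyl]prop-2-en-1-one | C=C(C)/C=C/c1c(OCOC)ccc(C(=O)/C=C/c2ccc(OCOC)cc2OCOC)c1OCOC | intermediate
15 | [(1R,4S)-4-[2,4-bis(methoxymethoxy)phenyl]-2-[(E)-2-[2,6-bis(methoxymethoxy)-3-[(E)-3-[2,4-bis(methoxymethoxy)phenyl]prop-2-enoyl]phenyl]ethenyl]-2-methylcyclobutyl][2-hydroxy-4-(methoxymethoxy)phenyl]methanone, both configurations at C2 (centre left open in the SMILES) | CC1(/C=C/c2c(OCOC)ccc(C(=O)/C=C/c3ccc(OCOC)cc3OCOC)c2OCOC)[C@H](C(=O)c2ccc(OCOC)cc2O)[C@@H](c2ccc(OCOC)cc2OCOC)C1 | intermediate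
16 | (E)-1-[3-[(1S,5S,6R)-5-[2,4-bis(methoxymethoxy)phenyl]-6-[2-hydroxy-4-(methoxymethoxy)benzoyl]-3-methylcyclohex-2-en-1-yl]-2,4-bis(methoxymethoxy)phenyl]-3-[2,4-bis(methoxymethoxy)phenyl]prop-2-en-1-one | CC1=C[C@H](c2c(OCOC)ccc(C(=O)/C=C/c3ccc(OCOC)cc3OCOC)c2OCOC)[C@H](C(=O)c2ccc(OCOC)cc2O)[C@@H](c2ccc(OCOC)cc2OCOC)C1 | intermediate
17 | (E)-1-[3-[(1S,5S,6R)-6-(2,4-dihydroxybenzoyl)-5-(2,4-dihydroxyphenyl)-3-methylcyclohex-2-en-1-yl]-2,4-dihydroxyphenyl]-3-(2,4-dihydroxyphenyl)prop-2-en-1-one | CC1=C[C@H](c2c(O)ccc(C(=O)/C=C/c3ccc(O)cc3O)c2O)[C@H](C(=O)c2ccc(O)cc2O)[C@@H](c2ccc(O)cc2O)C1 | target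

## Step count and risks

Total step count: 12. Longest linear sequence: 8 steps (steps 3, 6, 7, 8, 9, 10, 11, 12).

The three steps most likely to fail:

**Step 11 (proposed new ring expansion).** The risks are closure to the all-trans (exo-type) isomer, proton loss from the allyl cation to an open-chain triene, and MOM loss. The fallback uses known chemistry and sets out from chalcone 8 and diene chalcone 14. The two are combined directly in an asymmetric Diels–Alder cycloaddition promoted by a chiral borate Lewis acid made from B(OPh)3 and an axially chiral biaryl diol such as VANOL. The borate chelates the 2'-hydroxychalcone, and this is an established reaction for 2'-hydroxychalcones with 1-aryl-3-methylbutadienes. The diol enantiomer is chosen by the observed sense, and the endo adduct is separated from the exo isomer by chromatography. The fallback comes back to the route at compound 16 and makes no compound outside the list (none F0).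

**Step 10 (enantioselective [2+2]).** The risks are E/Z isomerisation or photodimerisation of 8, interference from the second chalcone chromophore in 14, and premature uncontrolled ionisation of 15 by the scandium catalyst. The fallback changes the order of assembly and sets out from chalcone 8 and the simpler diene ketone 13, which has no second enone. The same photocycloaddition gives the methyl-ketone vinylcyclobutane F1. This is ring-expanded under the step 11 conditions to the cyclohexenyl methyl ketone F2. A Claisen–Schmidt condensation of F2 with aldehyde 4 (KOH, EtOH, rt) then builds the second chalcone; the 2'-phenoxide of the aroyl group damps enolisation at C6. The fallback comes back to the route at compound 16.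

**Step 12 (global MOM removal).** The risks are acid-induced ketalisation of the C6 carbonyl by the neighbouring phenols, addition of a phenol to the ring alkene, and flavanone formation. The fallback sets out from compound 16 and avoids protic acid. TMSOTf with 2,2'-bipyridyl in CH2Cl2 at 0 °C exchanges every aryl MOM ether for a trimethylsilyl ether and silylates the free phenol, giving the octakis(trimethylsilyl) ether F3. Adding water at about pH 7 then hydrolyses the silyl ethers, and the fallback comes back to the route at compound 17.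

## Further compounds

F1 | step 10 | [(1R,4S)-2-[(E)-2-[3-acetyl-2,6-bis(methoxymethoxy)phenyl]ethenyl]-4-[2,4-bis(methoxymethoxy)phenyl]-2-methylcyclobutyl][2-hydroxy-4-(methoxymethoxy)phenyl]methanone, both configurations at C2 | CC1(/C=C/c2c(OCOC)ccc(C(C)=O)c2OCOC)[C@H](C(=O)c2ccc(OCOC)cc2O)[C@@H](c2ccc(OCOC)cc2OCOC)C1
F2 | step 10 | 1-[3-[(1S,5S,6R)-5-[2,4-bis(methoxymethoxy)phenyl]-6-[2-hydroxy-4-(methoxymethoxy)benzoyl]-3-methylcyclohex-2-en-1-yl]-2,4-bis(methoxymethoxy)phenyl]ethanone | CC1=C[C@H](c2c(OCOC)ccc(C(C)=O)c2OCOC)[C@H](C(=O)c2ccc(OCOC)cc2O)[C@@H](c2ccc(OCOC)cc2OCOC)C1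
F0 | step 11 | none | none
F3 | step 12 | octakis(trimethylsilyl) ether of 17 | CC1=C[C@H](c2c(O[Si](C)(C)C)ccc(C(=O)/C=C/c3ccc(O[Si](C)(C)C)cc3O[Si](C)(C)C)c2O[Si](C)(C)C)[C@H](C(=O)c2ccc(O[Si](C)(C)C)cc2O[Si](C)(C)C)[C@@H](c2ccc(O[Si](C)(C)C)cc2O[Si](C)(C)C)C1
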